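The runs were generated by integration with made-up constants; noise was put on by code.

66.7% of its charge is what partner has left in the flask at 50% conversion, if each substrate turned over takes one partner, whichever hand it is.

common to all: left-handed substrate 20 mM; right-handed substrate 20 mM; catalyst 0.40 mM
- Thursday's: partner 60 mM; the very flask that is asked about, followed so far
- flask: partner 60.0 mM

Thursday's run (percent of the left-handed substrate and right-handed substrate together charged)

| time / min | left-handed product / % | left-handed substrate / % |
|---|---|---|
| 10.0 | 10 | 40 |
| 20.0 | 18 | 33 |
| 30.0 | 24 | 22 |
| 40.0 | 30 | 19 |
| 50.0 | 31 | 16 |
| 60.0 | 36 | 15 |
| 80.0 | 40 | 10 |

(readings scatter by 1.5 percentage points)

- catalyst is single-handed; left-handed substrate and right-handed substrate are mirror images of each other, charged as a racemate, each of them at the stated concentration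
- no earlier run changes the charge of catalyst; that part of a forecast is a guess
- no earlier run changes the charge of partner; that part of a forecast is a guess

1. apparent order in catalyst when 50% of the left-handed substrate and right-handed substrate together are converted (percent change of the rate of making left-handed product for one percent more catalyst charged)
2. apparent order in partner when 50% of the left-handed substrate and right-handed substrate together are converted (percent change of the rate of making left-handed product for one percent more partner charged)
3. factor on the rate of making left-handed product when 50% of the left-handed substrate and right-handed substrate together are converted if partner is charged twice over

At fixed conversion the amount of partner used does not move with the charge, so one percent more charge is more than one percent more partner standing. That gives a factor of 1.50: the partner lever, the charge of partner over what stands at the moment of looking. A reagent in such excess that it stays constant, the pseudo-first-order case, has a lever of one; partner in this flask does not.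

Two views dispute the flask. I hold the rate first order in partner, so the apparent order is the lever itself, and a doubled charge multiplies what stands by 2.50. The forecast uses the same lever with an order of 0.85, on the ground that “a weaker order isn't excluded”, and gives 1.3 in partner and 2.2 on doubling. Both of us guess order one in catalyst, printed in the forecast as 1. No earlier run changes the charge of partner, so that part of each number is a guess.

The simulation gives 1.1 in catalyst, 1.6 in partner and 2.58 on doubling, so the order in partner is higher than the forecast's. It is also higher than my lever, by 0.1000, while the forecast's number is lower than the lever, by 0.200.

    partner + catalyst + left-handed substrate → catalyst + left-handed product (k = 70800 M⁻² h⁻¹)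
    partner + catalyst + right-handed substrate → catalyst + right-handed product (k = 27000 M⁻² h⁻¹)
    catalyst ⇌ dormant form (K = 1.17, k = 0.0719 h⁻¹)

Both paths use partner, the left-handed path at 2.6 times the rate of the right-handed one at the start. The weaker view has its region earlier in this flask: a lever of 1.3 belongs to partner at 76.9% of charge, which lies between 84.8% at 0.250 h and 66.7% at 0.821 h. At 1.25 h partner stands at 59.5%, a lever of 1.68.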